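Amber and ochre hold one charge and differ in the time of reading, 40 min against 12 min, so I need the excess of J over D as a function of how far a flask has gone.

| setting | dusk | autumn | amber | ochre |
|---|---|---|---|---|
| D | 7.4 mM | 16 mM | 11 mM | 11 mM |
| J | 7.4 mM | 16 mM | 11 mM | 11 mM |
| L | 3.1 mM (held) | 3.1 mM (held) | 3.1 mM (held) | 3.1 mM (held) |
| Q | 0.27 mM | 0.27 mM | 0.27 mM | 0.27 mM |
| remark | run made earlier | run made earlier |  |  |
| time |  |  | 40 min | 12 min |

| run | time / min | J / % | D / % |
|---|---|---|---|
| dusk | 5.00 | 49.6 | 45.5 |
| dusk | 10.0 | 48.6 | 38.8 |
| dusk | 15.0 | 48.7 | 32.3 |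
| dusk | 20.0 | 48.9 | 26.1 |
| dusk | 25.0 | 47.4 | 21.1 |
| dusk | 30.0 | 47.6 | 17.0 |
| autumn | 5.00 | 50.5 | 46.3 |
| autumn | 10.0 | 49.5 | 41.4 |
| autumn | 15.0 | 49.4 | 36.9 |
| autumn | 20.0 | 48.8 | 32.3 |
| autumn | 25.0 | 49.2 | 28.3 |
| autumn | 30.0 | 47.6 | 25.1 |

(scatter of a reading: 0.5 percentage points)

- Q is single-handed; D and J are mirror images of each other, charged as a racemate, each of them at the stated concentration
- at the start none of Z is dissolved
- what may be going on: Z + Q + D -> Q + E; Z + Q + J -> Q + G; L <-> Z; 2 Z -> X
- an excess is the difference of the two amounts in percent of their sum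
- an excess is below zero if the other one leads

- the flask that ends with the higher excess of J over D among what is left of the two, or "neither" when 2 percentage points or less lies between them (amber / ochre / neither)
- excess of J over D among what is left of the two at the end, amber
- excess of J over D among what is left of the two at the end, ochre

If D goes by Z + Q + D and J by Z + Q + J, each loss per unit of its own substrate carries the same cZ and cQ. Dividing one by the other removes them, and time with them, however Z arrives.

I read the last rows, column against column, with D and J each charged as half of the total. D stands at 17.0% in dusk and 25.1% in autumn, and J at 47.6% in both. Pooling the logarithms gives s = 18.0, the selectivity factor: the logarithm of the part of D left divided by that of the part of J left. It is rough, since J has lost 2.4 percentage points against a scatter of 0.5 points. So the part of J left is the part of D left raised to the power 1/s.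

Next I read down the D column from 10.0 min to the last reading. The logarithm falls at 0.0413 min⁻¹ in dusk, and less in autumn, at 0.0250 min⁻¹. Interpolating the reciprocal to cD = 11 mM gives 0.0324 min⁻¹, and the lines run back to a mean lag of 3.16 min. My reckoning leaves 30.3% of the D in amber and 75.1% in ochre. With s, that gives excesses of 51.1% and 13.5%.

The forecast says “The D loss is fast and J barely moves”; it names amber, with 54% there, above my figure, and 13.3% for ochre.

The flask gives 55.2% for amber and 13.1% for ochre, so amber ends higher.

    Z + Q + D → Q + E (k = 1.00 × 10⁵ M⁻² min⁻¹)
    Z + Q + J → Q + G (k = 4600 M⁻² min⁻¹)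
    L ⇌ Z, rate k3*(csat - [Z]) (kL = 0.150 min⁻¹)
    2 Z → X (k = 8.70 M⁻¹ min⁻¹)

Put the D actually left into the rule, 27% of its charge in amber and 76% in ochre, and s gives 54.8% and 12.9%. Ochre read at amber's time stands at 55.2% instead of 13.1%, so the difference in time is the main reason for the gap.

The neighbour with 0.11 mM of Q, like amber otherwise, keeps 51% of its D at 40 min, so s gives J left 96.3% and an excess of 31.0%. Computed, that flask has 97% and 31.3%.

The runs were generated by integration for substances that don't exist; the scatter is artificial.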